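**Retrosynthetic overview**

1. Numbering used throughout: C1 is the quaternary carbinol carbon, C2 and C5 carry the acetoxy groups, C3=C4 is the ring alkene, C1' is the side-chain carbonyl carbon. The strategy rests on the cyclopentene ring C1–C5 with three adjacent oxygenated carbons C5–C1–C2 next to the C3=C4 alkene, the tertiary C1 hydroxyl being trans to the C2 oxygen. A 3-substituted 4-pyranone leaves exactly this pattern when it contracts under light and the ring-contracted oxyallyl cation takes up water.
2. Target 15 ⇐ oxidation of the C1' carbinol ⇐ desilylation ⇐ acetylation of the C2 and C5 hydroxyls of triol 12 ⇐ 1,2-reduction of enone 11, which sets C5.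
3. Enone 11 ⇐ irradiation of pyranone 7 in aqueous acetonitrile. The pyranone C2–C6 bond becomes the target C2–C3 bond, the former ring oxygen becomes the C2 hydroxyl and water supplies the C1 hydroxyl. The cyclopentene is the only ring built in the route and it is closed here.
4. Pyranone 7 ⇐ silylation of carbinol 6 ⇐ Nozaki–Hiyama–Kishi coupling of 3-bromo-4H-pyran-4-one 3 with undecanal 4 ⇐ bromination of 4H-pyran-4-one 1.

Key step: step 4

Remark: the target is meso (mirror plane through C1 and the midpoint of C3=C4), so all chiral intermediates are racemic; the side-chain carbinol centre is not controlled and both epimers are carried on, one being drawn.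

**Route**

Step 1
Reactants: 1 4H-pyran-4-one
Product: 3 3-bromo-4H-pyran-4-one, via trans-2,3-dibromo-2,3-dihydro-4H-pyran-4-one 2 (not isolated)
Conditions: Br2 (1.0 equiv), CH2Cl2, 0 °C; then Et3N, 0 °C → rt
Reagents that add atoms: bromine, BrBr
Why: Bromination–dehydrobromination, in which bromine adds anti across the enol-ether-like pyranone C2=C3 bond and triethylamine then removes the acidic C3–H with loss of the C2 bromide next to the ring oxygen (E1cB), so that the halogen stays at C3 and the less nucleophilic monobromide is not brominated further.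

Step 2
Reactants: 3 3-bromo-4H-pyran-4-one; 4 undecanal
Product: 6 3-(1-hydroxyundecyl)-4H-pyran-4-one (racemic), via (4-oxo-4H-pyran-3-yl)chromium dichloride 5 (not isolated)
Conditions: CrCl2 (4 equiv), NiCl2 (5 mol %), degassed DMF, 25–40 °C; aq. NH4Cl
Reagents that add atoms: none
Why: Nozaki–Hiyama–Kishi coupling, in which zerovalent nickel formed in the flask inserts into the vinylic C–Br bond and hands the pyranonyl group to trivalent chromium, and the resulting organochromium 5 adds to the aldehyde but not to the vinylogous-ester carbonyl of the pyranone, which a magnesium or lithium reagent would attack; the new carbinol centre forms racemic and is removed in step 8.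

Step 3
Reactants: 6 3-(1-hydroxyundecyl)-4H-pyran-4-one
Product: 7 3-[1-(tert-butyldimethylsilyloxy)undecyl]-4H-pyran-4-one (racemic)
Conditions: TBSCl, imidazole, DMF, rt
Reagents that add atoms: tert-butyldimethylsilyl chloride, CC(C)(C)[Si](C)(C)Cl
Why: Imidazole-mediated silylation of a secondary alcohol, giving an ether that does not absorb at 254 nm, is not nucleophilic towards the later cation and is stable in neutral aqueous acetonitrile.

Step 4
Reactants: 7 3-[1-(tert-butyldimethylsilyloxy)undecyl]-4H-pyran-4-one; 8 water
Product: 11 trans-4,5-dihydroxy-5-[1-(tert-butyldimethylsilyloxy)undecyl]cyclopent-2-en-1-one, via epoxy oxyallyl zwitterion 9 (not isolated), via epoxy enol 10 (not isolated)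
Conditions: hν (254 nm, quartz vessel), MeCN/H2O 4:1, degassed, ca. 5 mM, 15–20 °C
Reagents that add atoms: water (compound 8), O
Why: Excitation of the pyranone leads to a disrotatory 4π electrocyclisation that joins pyranone C2 and C6 (target C2–C3), which closes the five-membered carbocycle and turns the ring oxygen into a cis-fused epoxide, giving the 6-oxabicyclo[3.1.0]hexenyl oxyallyl zwitterion 9. Water then adds to the alkyl-bearing oxyallyl terminus from the face opposite the epoxide to give enol 10, and the enol opens the epoxide by β-elimination to enone 11. The closest known reaction type is the photochemical ring contraction of 4-pyranones in hydroxylic solvents to trans-4-hydroxy-5-alkoxy- or 4,5-dihydroxycyclopent-2-enones. The C2 centre is fixed by the epoxide oxygen, which stays on the face where it formed, and the quaternary C1 centre by the anti approach of water, so the two hydroxyls end up trans; the side-chain centre need not exert control because both epimers converge in step 8. The step needs capture at the substituted terminus and not at the unsubstituted one: the extra alkyl group places more positive charge on that carbon, the inductive pull of the silyloxy group works against this, and the high water concentration is meant to outrun a 1,2-hydride shift from the side chain and rearrangement to a 2-pyranone. Since C1 carries no hydrogen, 11 cannot dehydrate to a cyclopentadienone, and irradiation is stopped at high conversion to limit secondary photolysis of the enone.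

Step 5
Reactants: 11 trans-4,5-dihydroxy-5-[1-(tert-butyldimethylsilyloxy)undecyl]cyclopent-2-en-1-one
Product: 12 2-[1-(tert-butyldimethylsilyloxy)undecyl]cyclopent-4-ene-1,2,3-triol (1-OH and 3-OH cis to each other and trans to 2-OH)
Conditions: NaBH4, CeCl3·7H2O, MeOH, −78 °C
Reagents that add atoms: none
Why: Luche 1,2-reduction, in which CeCl3 steers hydride to the carbonyl carbon and attack from the face anti to the branched C1 side chain and the C2 hydroxyl (the face of the small C1 hydroxyl) sets the C5 carbinol cis to the C2 hydroxyl and trans to the tertiary hydroxyl.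

Step 6
Reactants: 12 2-[1-(tert-butyldimethylsilyloxy)undecyl]cyclopent-4-ene-1,2,3-triol
Product: 13 2-hydroxy-2-[1-(tert-butyldimethylsilyloxy)undecyl]cyclopent-4-ene-1,3-diyl diacetate (acetoxy groups cis to each other and trans to the hydroxyl)
Conditions: Ac2O, pyridine, DMAP (cat.), CH2Cl2, 0 °C → rt
Reagents that add atoms: acetic anhydride, CC(=O)OC(C)=O
Why: DMAP-catalysed acylation takes both secondary allylic hydroxyls, while the tertiary C1 hydroxyl, flanked by two substituted carbons and the branched side chain, should stay free under these mild conditions; no stereocentre is touched.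

Step 7
Reactants: 13 2-hydroxy-2-[1-(tert-butyldimethylsilyloxy)undecyl]cyclopent-4-ene-1,3-diyl diacetate
Product: 14 2-hydroxy-2-(1-hydroxyundecyl)cyclopent-4-ene-1,3-diyl diacetate (ring configuration unchanged)
Conditions: HF·pyridine, THF/pyridine, 0 °C → rt
Reagents that add atoms: none
Why: Acidic fluoride desilylation cleaves the Si–O bond without forming the basic alkoxide that tetrabutylammonium fluoride would give, which should suppress migration of an acetyl group to the freed side-chain hydroxyl; acetates and the allylic system tolerate HF·pyridine.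

Step 8
Reactants: 14 2-hydroxy-2-(1-hydroxyundecyl)cyclopent-4-ene-1,3-diyl diacetate
Product: 15 2-hydroxy-2-undecanoylcyclopent-4-ene-1,3-diyl diacetate (meso; the target)
Conditions: Dess–Martin periodinane, CH2Cl2, 0 °C → rt
Reagents that add atoms: none
Why: Dess–Martin oxidation converts the only free secondary hydroxyl into the ketone without cleaving the bond to the adjacent tertiary carbinol, removes the uncontrolled side-chain stereocentre so that both epimers converge on the meso target, and is mild enough to avoid α-ketol rearrangement and acetyl migration.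

**Compound list**

1 | 4H-pyran-4-one | O=C1C=COC=C1 | starting material
2 | trans-2,3-dibromo-2,3-dihydro-4H-pyran-4-one (racemic; not isolated) | O=C1C=CO[C@H](Br)[C@H]1Br | intermediate
3 | 3-bromo-4H-pyran-4-one | O=C1C=COC=C1Br | intermediate
4 | undecanal | CCCCCCCCCCC=O | starting material
5 | (4-oxo-4H-pyran-3-yl)chromium dichloride (DMF-solvated; not isolated) | O=C1C=COC=C1[Cr](Cl)Cl | intermediate
6 | 3-(1-hydroxyundecyl)-4H-pyran-4-one (racemic, one enantiomer drawn) | CCCCCCCCCC[C@H](O)C1=COC=CC1=O | intermediate
7 | 3-[1-(tert-butyldimethylsilyloxy)undecyl]-4H-pyran-4-one (racemic, one enantiomer drawn) | CCCCCCCCCC[C@H](O[Si](C)(C)C(C)(C)C)C1=COC=CC1=O | intermediate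
8 | water | O | starting material
9 | 2-[1-(tert-butyldimethylsilyloxy)undecyl]-6-oxabicyclo[3.1.0]hex-3-en-2-ylium-3-olate (epoxy oxyallyl zwitterion, cis-fused epoxide; not isolated) | CCCCCCCCCC[C@H](O[Si](C)(C)C(C)(C)C)[C+]1C([O-])=C[C@@H]2O[C@H]12 | intermediate
10 | 2-[1-(tert-butyldimethylsilyloxy)undecyl]-6-oxabicyclo[3.1.0]hex-3-ene-2,3-diol (epoxy enol, 2-OH anti to the epoxide; not isolated) | CCCCCCCCCC[C@H](O[Si](C)(C)C(C)(C)C)[C@]1(O)C(O)=C[C@@H]2O[C@H]12 | intermediate
11 | trans-4,5-dihydroxy-5-[1-(tert-butyldimethylsilyloxy)undecyl]cyclopent-2-en-1-one (racemic; two side-chain epimers, one drawn) | CCCCCCCCCC[C@H](O[Si](C)(C)C(C)(C)C)[C@@]1(O)[C@@H](O)C=CC1=O | intermediate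
12 | 2-[1-(tert-butyldimethylsilyloxy)undecyl]cyclopent-4-ene-1,2,3-triol, 1-OH and 3-OH cis to each other and trans to 2-OH (racemic; two side-chain epimers) | CCCCCCCCCC[C@H](O[Si](C)(C)C(C)(C)C)[C@@]1(O)[C@@H](O)C=C[C@H]1O | intermediate
13 | 2-hydroxy-2-[1-(tert-butyldimethylsilyloxy)undecyl]cyclopent-4-ene-1,3-diyl diacetate, acetoxy groups cis to each other and trans to the hydroxyl | CCCCCCCCCC[C@H](O[Si](C)(C)C(C)(C)C)[C@@]1(O)[C@@H](OC(C)=O)C=C[C@H]1OC(C)=O | intermediate
14 | 2-hydroxy-2-(1-hydroxyundecyl)cyclopent-4-ene-1,3-diyl diacetate, same ring configuration (two side-chain epimers) | CCCCCCCCCC[C@H](O)[C@@]1(O)[C@@H](OC(C)=O)C=C[C@H]1OC(C)=O | intermediate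
15 | 2-hydroxy-2-undecanoylcyclopent-4-ene-1,3-diyl diacetate, meso, acetoxy groups cis to each other and trans to the tertiary hydroxyl (CNP0208983.3) | CCCCCCCCCCC(=O)[C@@]1(O)[C@@H](OC(C)=O)C=C[C@H]1OC(C)=O | target

**Step count**

Total steps: 8. Longest linear sequence: 8 steps (1 → 15).

**Steps most likely to fail**

Step 4. What may go wrong: water may add to the unsubstituted oxyallyl terminus, a hydride may shift from the side-chain carbinol carbon to the cationic centre, the zwitterion may rearrange to a 2-pyranone, or the enone product may be photolysed further. Fallback (thermal route without photochemistry), setting out from undecanal 4 and returning at 11: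
- A Morita–Baylis–Hillman reaction with cyclopent-2-en-1-one (PBu3 and a phenol co-catalyst, THF) should give 2-(1-hydroxyundecyl)cyclopent-2-en-1-one F1.
- Silylation (TBSCl, imidazole, DMF) gives 2-[1-(tert-butyldimethylsilyloxy)undecyl]cyclopent-2-en-1-one F2.
- Weitz–Scheffer epoxidation (H2O2, NaOH, MeOH, 0 °C) should give the epoxy ketone 1-[1-(tert-butyldimethylsilyloxy)undecyl]-6-oxabicyclo[3.1.0]hexan-2-one F3.
- Enolisation at the only enolisable carbon (lithium diisopropylamide, Me3SiCl, THF, −78 °C) gives the trimethylsilyl enol ether F4.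
- Saegusa–Ito oxidation (Pd(OAc)2, MeCN) gives the epoxy enone 1-[1-(tert-butyldimethylsilyloxy)undecyl]-6-oxabicyclo[3.1.0]hex-3-en-2-one F5.
- Acid-catalysed hydrolysis (dilute HClO4, THF/H2O, 0 °C) should open the epoxide at the allylic CH carbon with inversion, which places the new secondary hydroxyl trans to the tertiary one and returns to the route at 11.

Step 2. What may go wrong: slow insertion into the vinylic C–Br bond, reductive loss of bromine back to 1, or pinacol-type self-coupling of the aldehyde. Fallback (aldol addition and dehydrogenation in place of a vinyl–metal addition), setting out from undecanal 4 and returning at 7: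
- The kinetic lithium enolate of commercial 2,3-dihydro-4H-pyran-4-one (lithium diisopropylamide, THF, −78 °C) should add to the aldehyde to give 3-(1-hydroxyundecyl)-2,3-dihydro-4H-pyran-4-one F6 as a diastereomer mixture.
- Silylation (TBSCl, imidazole, DMF) gives 3-[1-(tert-butyldimethylsilyloxy)undecyl]-2,3-dihydro-4H-pyran-4-one F7.
- Soft enolisation (TMSOTf, Et3N, CH2Cl2, 0 °C) gives 3-[1-(tert-butyldimethylsilyloxy)undecyl]-4-(trimethylsilyloxy)-2H-pyran F8.
- Saegusa–Ito oxidation (Pd(OAc)2, MeCN) removes the hydrogens at pyranone C2 and C3 and returns to the route at 7. The ring stereocentre of F6 is destroyed and the side-chain centre is carried as a mixture, so neither matters.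

Step 5. What may go wrong: poor facial selectivity of hydride delivery, giving the C5 epimer, or competing conjugate reduction. Fallback (hydroxyl-directed delivery in place of steric approach control), setting out from 11 and returning at 13:
- The single secondary hydroxyl is acetylated first (Ac2O, pyridine, 0 °C) to give trans-4-acetoxy-5-hydroxy-5-[1-(tert-butyldimethylsilyloxy)undecyl]cyclopent-2-en-1-one F9. Only the tertiary C1 hydroxyl is then free, and F9 cannot eliminate acetic acid because C1 bears no hydrogen.
- Me4NBH(OAc)3 in MeCN/AcOH at −20 °C should bind to that hydroxyl and deliver hydride within the complex to the carbonyl face it occupies, giving 2,3-dihydroxy-2-[1-(tert-butyldimethylsilyloxy)undecyl]cyclopent-4-en-1-yl acetate F10 with the new hydroxyl trans to the tertiary one.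
- Acetylation of F10 (Ac2O, pyridine, DMAP) returns to the route at 13.

**Further compounds**

F1 | step 4 | 2-(1-hydroxyundecyl)cyclopent-2-en-1-one (racemic) | CCCCCCCCCC[C@H](O)C1=CCCC1=O
F2 | step 4 | 2-[1-(tert-butyldimethylsilyloxy)undecyl]cyclopent-2-en-1-one | CCCCCCCCCC[C@H](O[Si](C)(C)C(C)(C)C)C1=CCCC1=O
F3 | step 4 | 1-[1-(tert-butyldimethylsilyloxy)undecyl]-6-oxabicyclo[3.1.0]hexan-2-one (cis-fused epoxy ketone, one side-chain epimer drawn) | CCCCCCCCCC[C@H](O[Si](C)(C)C(C)(C)C)[C@@]12O[C@@H]1CCC2=O
F4 | step 4 | 1-[1-(tert-butyldimethylsilyloxy)undecyl]-2-(trimethylsilyloxy)-6-oxabicyclo[3.1.0]hex-2-ene | CCCCCCCCCC[C@H](O[Si](C)(C)C(C)(C)C)[C@@]12O[C@@H]1CC=C2O[Si](C)(C)C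
F5 | step 4 | 1-[1-(tert-butyldimethylsilyloxy)undecyl]-6-oxabicyclo[3.1.0]hex-3-en-2-one | CCCCCCCCCC[C@H](O[Si](C)(C)C(C)(C)C)[C@@]12O[C@@H]1C=CC2=O
F6 | step 2 | 3-(1-hydroxyundecyl)-2,3-dihydro-4H-pyran-4-one (diastereomer mixture, one drawn) | CCCCCCCCCC[C@H](O)[C@@H]1COC=CC1=O
F7 | step 2 | 3-[1-(tert-butyldimethylsilyloxy)undecyl]-2,3-dihydro-4H-pyran-4-one | CCCCCCCCCC[C@H](O[Si](C)(C)C(C)(C)C)[C@@H]1COC=CC1=O
F8 | step 2 | 3-[1-(tert-butyldimethylsilyloxy)undecyl]-4-(trimethylsilyloxy)-2H-pyran | CCCCCCCCCC[C@H](O[Si](C)(C)C(C)(C)C)C1=C(O[Si](C)(C)C)C=COC1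
F9 | step 5 | trans-4-acetoxy-5-hydroxy-5-[1-(tert-butyldimethylsilyloxy)undecyl]cyclopent-2-en-1-one | CCCCCCCCCC[C@H](O[Si](C)(C)C(C)(C)C)[C@@]1(O)[C@@H](OC(C)=O)C=CC1=O
F10 | step 5 | 2,3-dihydroxy-2-[1-(tert-butyldimethylsilyloxy)undecyl]cyclopent-4-en-1-yl acetate (acetoxy and 3-hydroxyl cis, both trans to the 2-hydroxyl) | CCCCCCCCCC[C@H](O[Si](C)(C)C(C)(C)C)[C@@]1(O)[C@@H](OC(C)=O)C=C[C@H]1O
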